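A direct plan would buy both phenol rings: a 3,5-dioxygenated benzoate would be dibrominated to A1, benzylated twice by Negishi coupling and adjusted to aldehyde A2; lithiated toluate A3 would add to A2 and lactonise to isochromanone A4, which would be opened by base to a stilbene acid and saturated to acid A5; the carboxyl group would then be turned into the third benzyl group by way of ketone A6 before hydrogenolysis. Its weakest points would be:
(a) the conversion of the carboxyl group of A5 into a 4-hydroxybenzyl group (amide, aryl addition, hydride reduction, deoxygenation): four steps on the most advanced material that add one aryl ring and then erase every function they made;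
(b) the twofold sp3–sp2 coupling on A1, where each bromide sits between two ortho substituents, so that mono-coupling and protodebromination would compete;
(c) the detour through lactone A4, which would build a ring and a stereocentre only to destroy both by elimination and a large excess of diimide, merely to leave a CH2CH2 bridge.

**Plan of the new route**
Numbering: ring A C1 (OMe), C2 (H), C3 (OH), C4 and C6 (ArCH2), C5 (bridge); ring B C1' (bridge), C3' (OH), C6' (ArCH2).
Enabling feature: in both rings the bridge carbon (C5, C1') is bonded to a benzyl-bearing carbon (C4, C6') that has oxygen on its ortho carbon (C3) and/or para carbon (C1; C3'). This is the imprint of an aroylalkyne that has taken up a 1,3-dioxygenated diene, and the six carbons C4–C5–CH2–CH2–C1'–C6' are hexa-1,5-diyne.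
Cuts: ring A at C3–C4 and C5–C6 (diene 10 supplies C6–C1–C2–C3 with the C6 benzyl group, the OMe and the future OH); ring B at C1'–C2' and C5'–C6' (Danishefsky's diene); the benzylic CH2 groups at C4 and C6' stay aroyl C=O groups until the end.
Order: bridge and both benzylic carbons first (bis-ynone 3), then ring A (step 5), then ring B (step 6), then both C=O groups to CH2 in one operation and hydrogenolysis.
No aryl–benzyl coupling on a crowded ring, no carboxyl-to-benzyl sequence and no ring or stereocentre made to be destroyed occur. The C=O groups that are removed are the ones that drive both annulations, and the diene itself tells OH from OMe on ring A.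

Key step: step 5

Remark: diene 10 and cycloadducts 11 and 15 are expected as isomer mixtures; all their stereogenic elements vanish on aromatisation, and the target is achiral.

Step 1
Reactants: 1 hexa-1,5-diyne; 2 4-(benzyloxy)benzoyl chloride (2.2 equiv)
Product: 3 1,8-bis[4-(benzyloxy)phenyl]octa-2,6-diyne-1,8-dione
Conditions: PdCl2(PPh3)2 (2 mol%), CuI (4 mol%), Et3N (2.5 equiv), THF, rt, argon
Reagents that add atoms: none
Why: Twofold acyl Sonogashira coupling (the acid chloride adds to zerovalent palladium formed in situ, the copper acetylide transmetalates, reductive elimination gives the ynone) is a standard route to 1-aryl-alk-2-yn-1-ones; both alkyne termini are equivalent and the benzyl ethers are inert.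

Step 2
Reactants: 4 methyl acetoacetate; 5 4-(benzyloxy)benzyl chloride
Product: 7 methyl 5-[4-(benzyloxy)phenyl]-3-oxopentanoate, via sodium lithium dianion 6 (not isolated)
Conditions: NaH (1.1 equiv), THF, 0 °C; n-BuLi (1.05 equiv), 0 °C; then 5, 0 °C → rt; 1 M HCl
Reagents that add atoms: none
Why: Weiler-type dianion alkylation, in which the more basic terminal carbanion of the acetoacetate dianion is alkylated by the benzylic chloride, so only γ-substitution should occur.

Step 3
Reactants: 7 methyl 5-[4-(benzyloxy)phenyl]-3-oxopentanoate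
Product: 8 methyl (2E)-5-[4-(benzyloxy)phenyl]-3-methoxypent-2-enoate
Conditions: HC(OMe)3 (3 equiv), MeOH, conc. H2SO4 (cat.), rt → 50 °C; volatiles distilled off
Reagents that add atoms: trimethyl orthoformate, COC(OC)OC
Why: Acid-catalysed ketalisation by the orthoformate and loss of methanol should give the conjugated (E)-3-methoxy-2-enoate, the thermodynamic isomer, as in the preparation of methyl 3-methoxycrotonate.

Step 4
Reactants: 8 methyl (2E)-5-[4-(benzyloxy)phenyl]-3-methoxypent-2-enoate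
Product: 10 ({5-[4-(benzyloxy)phenyl]-1,3-dimethoxypenta-1,3-dien-1-yl}oxy)trimethylsilane (mixture of C=C isomers), via lithium dienolate 9 (not isolated)
Conditions: LiN(i-Pr)2 (LDA, 1.1 equiv), THF, −78 °C; Me3SiCl (1.3 equiv), −78 → 0 °C; concentrated, taken up in dry pentane, filtered, evaporated; used at once
Reagents that add atoms: chlorotrimethylsilane, C[Si](C)(C)Cl
Why: γ-Deprotonation of the 3-methoxy-enoate and O-silylation of the extended ester enolate give a Brassard-type 1,3-dioxygenated diene; the vinyl hydrogen at C2 is not acidic, so only the γ-CH2 should be deprotonated.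

Step 5 (key step)
Reactants: 3 1,8-bis[4-(benzyloxy)phenyl]octa-2,6-diyne-1,8-dione (3.0 equiv); 10 ({5-[4-(benzyloxy)phenyl]-1,3-dimethoxypenta-1,3-dien-1-yl}oxy)trimethylsilane
Product: 13 1-[4-(benzyloxy)phenyl]-5-{2-[4-(benzyloxy)benzoyl]-6-[4-(benzyloxy)benzyl]-3-hydroxy-5-methoxyphenyl}pent-2-yn-1-one, via cyclohexadiene cycloadduct 11 (not isolated), via aryl trimethylsilyl ether 12 (not isolated)
Conditions: toluene, 110–130 °C, sealed tube, argon; then 1 M HCl, THF, rt; unreacted 3 recovered by chromatography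
Reagents that add atoms: none
Why: Thermal normal-demand [4+2] cycloaddition of the electron-rich diene 10 to one aroylalkyne of 3 (concerted but asynchronous, or addition of the diene terminus to the ynone followed by closure of the allenolate onto the silyloxy-oxocarbenium carbon; both paths give 11), then 1,4-elimination of methanol across C3/C6 and hydrolysis of the aryl silyl ether; the closest known reaction type is the benzannulation of 1-alkoxy-1-silyloxy-3-alkoxybutadienes with alk-2-ynoates and ynones to orsellinate-type 2-hydroxy-4-methoxy-6-alkylaryl carbonyl compounds. Ring A is closed by intermolecular [4+2] cycloaddition, which forms C5–C6 and C3–C4 in one operation and places all five substituents of the ring. The two sp3 centres of 11 (C3 and C6) are uncontrolled and vanish on aromatisation, so the isomer mixture of 10 is immaterial (an isomer that cannot reach the concerted geometry can still react by the stepwise path). Regioselectivity is needed and is secured by polarisation: the largest HOMO coefficient of 10 lies on its benzyl-bearing terminus, which bonds to the β-carbon of the ynone, so the ketene acetal carbon ends next to the aroyl group; this puts OH (from the ketene acetal, chelated to the C=O) at C3 and OMe (from the enol ether) at C1 without any selective methylation. Site selectivity between the two equivalent ynones is only statistical and is secured by the threefold excess of 3, whose ynones are insulated by the CH2CH2 unit. The benzyl ethers and the second ynone are inert under the neutral thermal conditions.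

Step 6
Reactants: 13 1-[4-(benzyloxy)phenyl]-5-{2-[4-(benzyloxy)benzoyl]-6-[4-(benzyloxy)benzyl]-3-hydroxy-5-methoxyphenyl}pent-2-yn-1-one; 14 (E)-1-methoxy-3-(trimethylsilyloxy)buta-1,3-diene (Danishefsky's diene, 4 equiv)
Product: 17 [2-(2-{2-[4-(benzyloxy)benzoyl]-6-[4-(benzyloxy)benzyl]-3-hydroxy-5-methoxyphenyl}ethyl)-4-hydroxyphenyl][4-(benzyloxy)phenyl]methanone, via cyclohexadiene cycloadduct 15 (not isolated), via aryl trimethylsilyl ether 16 (not isolated)
Conditions: toluene, 120 °C, sealed tube, argon; then 1 M HCl, THF, rt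
Reagents that add atoms: none
Why: Diels–Alder reaction of Danishefsky's diene with the remaining aroylalkyne and loss of methanol (a regiospecific phenol synthesis): the CH2 terminus of the diene bonds to the β-carbon of the ynone, so the new OH ends para to the aroyl group and meta to the bridge as ring B requires, and the excess diene covers any loss to the chelated phenol.

Step 7
Reactants: 17 [2-(2-{2-[4-(benzyloxy)benzoyl]-6-[4-(benzyloxy)benzyl]-3-hydroxy-5-methoxyphenyl}ethyl)-4-hydroxyphenyl][4-(benzyloxy)phenyl]methanone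
Product: 18 2,4-bis[4-(benzyloxy)benzyl]-3-(2-{2-[4-(benzyloxy)benzyl]-5-hydroxyphenyl}ethyl)-5-methoxyphenol
Conditions: Et3SiH (8 equiv), CF3CO2H/CH2Cl2 (1:2), 0 °C → rt
Reagents that add atoms: none
Why: Ionic hydrogenation, in which each protonated diaryl ketone is a carbenium ion stabilised by para-alkoxy and ortho- or para-hydroxy groups and is reduced twice by the silane to the diarylmethane, as in the reduction of 4-acylresorcinols and 4-alkoxybenzophenones; the silane should trap the benzylic cations faster than any ring carbon.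

Step 8
Reactants: 18 2,4-bis[4-(benzyloxy)benzyl]-3-(2-{2-[4-(benzyloxy)benzyl]-5-hydroxyphenyl}ethyl)-5-methoxyphenol
Product: 19 2,4-bis(4-hydroxybenzyl)-3-{2-[5-hydroxy-2-(4-hydroxybenzyl)phenyl]ethyl}-5-methoxyphenol (CNP0147493.0)
Conditions: H2 (1 atm), 10% Pd/C, EtOAc/MeOH, rt
Reagents that add atoms: none
Why: Catalytic hydrogenolysis cleaves the three aryl benzyl ethers, while the aryl methyl ether and the diarylmethane and bibenzyl C–C bonds are inert.

## Compound list

1 | hexa-1,5-diyne | C#CCCC#C | starting material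
2 | 4-(benzyloxy)benzoyl chloride | O=C(Cl)c1ccc(OCc2ccccc2)cc1 | starting material
3 | 1,8-bis[4-(benzyloxy)phenyl]octa-2,6-diyne-1,8-dione | O=C(C#CCCC#CC(=O)c1ccc(OCc2ccccc2)cc1)c1ccc(OCc2ccccc2)cc1 | intermediate
4 | methyl acetoacetate | COC(=O)CC(C)=O | starting material
5 | 4-(benzyloxy)benzyl chloride | ClCc1ccc(OCc2ccccc2)cc1 | starting material
6 | sodium lithium dianion of methyl acetoacetate (formed in situ) | [Na+].[Li+].[CH2-]C(=O)[CH-]C(=O)OC | intermediate
7 | methyl 5-[4-(benzyloxy)phenyl]-3-oxopentanoate | COC(=O)CC(=O)CCc1ccc(OCc2ccccc2)cc1 | intermediate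
8 | methyl (2E)-5-[4-(benzyloxy)phenyl]-3-methoxypent-2-enoate | COC(=O)/C=C(/OC)CCc1ccc(OCc2ccccc2)cc1 | intermediate
9 | lithium dienolate of 8 (formed in situ; C=C geometry not defined) | COC(=CC(OC)=CCc1ccc(OCc2ccccc2)cc1)O[Li] | intermediate
10 | ({5-[4-(benzyloxy)phenyl]-1,3-dimethoxypenta-1,3-dien-1-yl}oxy)trimethylsilane (mixture of C=C isomers) | COC(=CC(OC)=CCc1ccc(OCc2ccccc2)cc1)O[Si](C)(C)C | intermediate
11 | 1-[4-(benzyloxy)phenyl]-5-{2-[4-(benzyloxy)benzoyl]-6-[4-(benzyloxy)benzyl]-3,5-dimethoxy-3-(trimethylsilyloxy)cyclohexa-1,4-dien-1-yl}pent-2-yn-1-one (racemic mixture of diastereomers, formed in situ) | COC1=CC(OC)(O[Si](C)(C)C)C(C(=O)c2ccc(OCc3ccccc3)cc2)=C(CCC#CC(=O)c2ccc(OCc3ccccc3)cc2)C1Cc1ccc(OCc2ccccc2)cc1 | intermediate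
12 | trimethylsilyl ether of 13 at the ring A hydroxyl (formed in situ) | O=C(C#CCCc1c(C(=O)c2ccc(OCc3ccccc3)cc2)c(O[Si](C)(C)C)cc(OC)c1Cc1ccc(OCc2ccccc2)cc1)c1ccc(OCc2ccccc2)cc1 | intermediate
13 | 1-[4-(benzyloxy)phenyl]-5-{2-[4-(benzyloxy)benzoyl]-6-[4-(benzyloxy)benzyl]-3-hydroxy-5-methoxyphenyl}pent-2-yn-1-one | O=C(C#CCCc1c(C(=O)c2ccc(OCc3ccccc3)cc2)c(O)cc(OC)c1Cc1ccc(OCc2ccccc2)cc1)c1ccc(OCc2ccccc2)cc1 | intermediate
14 | (E)-1-methoxy-3-(trimethylsilyloxy)buta-1,3-diene (Danishefsky's diene) | CO/C=C/C(=C)O[Si](C)(C)C | starting material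
15 | [2-(2-{2-[4-(benzyloxy)benzoyl]-6-[4-(benzyloxy)benzyl]-3-hydroxy-5-methoxyphenyl}ethyl)-6-methoxy-4-(trimethylsilyloxy)cyclohexa-1,4-dien-1-yl][4-(benzyloxy)phenyl]methanone (racemic, formed in situ) | COC1C=C(O[Si](C)(C)C)CC(CCc2c(C(=O)c3ccc(OCc4ccccc4)cc3)c(O)cc(OC)c2Cc2ccc(OCc3ccccc3)cc2)=C1C(=O)c1ccc(OCc2ccccc2)cc1 | intermediate
16 | trimethylsilyl ether of 17 at the ring B hydroxyl (formed in situ) | O=C(c1ccc(OCc2ccccc2)cc1)c1ccc(O[Si](C)(C)C)cc1CCc1c(C(=O)c2ccc(OCc3ccccc3)cc2)c(O)cc(OC)c1Cc1ccc(OCc2ccccc2)cc1 | intermediate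
17 | [2-(2-{2-[4-(benzyloxy)benzoyl]-6-[4-(benzyloxy)benzyl]-3-hydroxy-5-methoxyphenyl}ethyl)-4-hydroxyphenyl][4-(benzyloxy)phenyl]methanone | O=C(c1ccc(OCc2ccccc2)cc1)c1ccc(O)cc1CCc1c(C(=O)c2ccc(OCc3ccccc3)cc2)c(O)cc(OC)c1Cc1ccc(OCc2ccccc2)cc1 | intermediate
18 | 2,4-bis[4-(benzyloxy)benzyl]-3-(2-{2-[4-(benzyloxy)benzyl]-5-hydroxyphenyl}ethyl)-5-methoxyphenol | COc1cc(O)c(Cc2ccc(OCc3ccccc3)cc2)c(CCc2cc(O)ccc2Cc2ccc(OCc3ccccc3)cc2)c1Cc1ccc(OCc2ccccc2)cc1 | intermediate
19 | 2,4-bis(4-hydroxybenzyl)-3-{2-[5-hydroxy-2-(4-hydroxybenzyl)phenyl]ethyl}-5-methoxyphenol (achiral) | COc1cc(O)c(Cc2ccc(O)cc2)c(CCc2cc(O)ccc2Cc2ccc(O)cc2)c1Cc1ccc(O)cc1 | target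

Total step count: 8. Longest linear sequence: 7 (steps 2 to 8); step 1 is a one-step branch.

**Steps most likely to fail**

1. Step 5. The cycloaddition may stall because the benzyl-bearing diene terminus is hindered and the diene is an isomer mixture, so that thermal silyl migration or hydrolysis of the ketene acetal outruns annulation; over-annulation of both ynones is the second concern. The fallback sets out from 3 and returns at 13, and adds the ring A benzyl group after the ring is made. Commercial methyl (E)-3-methoxybut-2-enoate would be converted with LDA and Me3SiCl into the unhindered diene [(1,3-dimethoxybuta-1,3-dien-1-yl)oxy]trimethylsilane F1. Cycloaddition of F1 with excess 3 in toluene would give the cyclohexa-1,4-diene cycloadduct 1-[4-(benzyloxy)phenyl]-5-{2-[4-(benzyloxy)benzoyl]-3,5-dimethoxy-3-(trimethylsilyloxy)cyclohexa-1,4-dien-1-yl}pent-2-yn-1-one F2. Acid work-up would convert F2 into the phenol 1-[4-(benzyloxy)phenyl]-5-{2-[4-(benzyloxy)benzoyl]-3-hydroxy-5-methoxyphenyl}pent-2-yn-1-one F3, in which C6 of ring A is free. N-Bromosuccinimide (MeCN, 0 °C) should brominate para to the chelated hydroxyl to give 1-[4-(benzyloxy)phenyl]-5-{2-[4-(benzyloxy)benzoyl]-6-bromo-3-hydroxy-5-methoxyphenyl}pent-2-yn-1-one F4. Negishi coupling of F4 with excess [4-(benzyloxy)benzyl]zinc chloride F5 (from 5, Zn, LiCl, THF; Pd(OAc)2, SPhos) would then give 13.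

2. Step 7. Benzyl ethers may be lost to the acid, hydride transfer to the doubly ortho-substituted carbonyl on ring A may be slow, or the ring A benzylic cation may close a seven-membered ring onto C2' of ring B. The fallback sets out from 17 and returns at 19, and avoids free cations. LiAlH4 (THF, 0 °C → reflux, Fieser work-up) would reduce both ketones to the bis(benzhydrol) 4-[4-(benzyloxy)benzyl]-2-{[4-(benzyloxy)phenyl](hydroxy)methyl}-3-[2-(2-{[4-(benzyloxy)phenyl](hydroxy)methyl}-5-hydroxyphenyl)ethyl]-5-methoxyphenol F6 (mixture of diastereomers). Hydrogenation of F6 (H2, Pd/C, EtOAc/MeOH, a little AcOH) would cleave the two doubly benzylic C–OH bonds together with the three benzyl ethers and give 19 directly.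

3. Step 4. γ-Deprotonation may be incomplete, C-silylation may compete, or the silyl ketene acetal may hydrolyse on isolation. The fallback sets out from 7 and returns at 13; it uses soft enolisation in place of the lithium amide and introduces the methyl ether afterwards. Keto ester 7 with Me3SiOTf (2.2 equiv) and Et3N in Et2O would pass through the silyl enol ether methyl 5-[4-(benzyloxy)phenyl]-3-(trimethylsilyloxy)pent-2-enoate F7 to the bis(silyloxy)diene ({5-[4-(benzyloxy)phenyl]-1-methoxypenta-1,3-diene-1,3-diyl}bis(oxy))bis(trimethylsilane) F8. Cycloaddition of F8 with excess 3 would give the cycloadduct 1-[4-(benzyloxy)phenyl]-5-{2-[4-(benzyloxy)benzoyl]-6-[4-(benzyloxy)benzyl]-3-methoxy-3,5-bis(trimethylsilyloxy)cyclohexa-1,4-dien-1-yl}pent-2-yn-1-one F9. Acid work-up would give the resorcinol 1-[4-(benzyloxy)phenyl]-5-{2-[4-(benzyloxy)benzoyl]-6-[4-(benzyloxy)benzyl]-3,5-dihydroxyphenyl}pent-2-yn-1-one F10. Methylation of F10 with MeI (excess) and K2CO3 (1.1 equiv) in acetone at rt should take place only at the non-chelated, more acidic hydroxyl para to the carbonyl group and give 13.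

## Further compounds

F1 | step 5 | [(1,3-dimethoxybuta-1,3-dien-1-yl)oxy]trimethylsilane | COC(=CC(OC)=C)O[Si](C)(C)C
F2 | step 5 | 1-[4-(benzyloxy)phenyl]-5-{2-[4-(benzyloxy)benzoyl]-3,5-dimethoxy-3-(trimethylsilyloxy)cyclohexa-1,4-dien-1-yl}pent-2-yn-1-one (racemic) | COC1=CC(OC)(O[Si](C)(C)C)C(C(=O)c2ccc(OCc3ccccc3)cc2)=C(CCC#CC(=O)c2ccc(OCc3ccccc3)cc2)C1
F3 | step 5 | 1-[4-(benzyloxy)phenyl]-5-{2-[4-(benzyloxy)benzoyl]-3-hydroxy-5-methoxyphenyl}pent-2-yn-1-one | O=C(C#CCCc1cc(OC)cc(O)c1C(=O)c1ccc(OCc2ccccc2)cc1)c1ccc(OCc2ccccc2)cc1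
F4 | step 5 | 1-[4-(benzyloxy)phenyl]-5-{2-[4-(benzyloxy)benzoyl]-6-bromo-3-hydroxy-5-methoxyphenyl}pent-2-yn-1-one | O=C(C#CCCc1c(Br)c(OC)cc(O)c1C(=O)c1ccc(OCc2ccccc2)cc1)c1ccc(OCc2ccccc2)cc1
F5 | step 5 | [4-(benzyloxy)benzyl]zinc chloride | Cl[Zn]Cc1ccc(OCc2ccccc2)cc1
F6 | step 7 | 4-[4-(benzyloxy)benzyl]-2-{[4-(benzyloxy)phenyl](hydroxy)methyl}-3-[2-(2-{[4-(benzyloxy)phenyl](hydroxy)methyl}-5-hydroxyphenyl)ethyl]-5-methoxyphenol (mixture of diastereomers) | OC(c1ccc(OCc2ccccc2)cc1)c1ccc(O)cc1CCc1c(C(O)c2ccc(OCc3ccccc3)cc2)c(O)cc(OC)c1Cc1ccc(OCc2ccccc2)cc1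
F7 | step 4 | methyl 5-[4-(benzyloxy)phenyl]-3-(trimethylsilyloxy)pent-2-enoate (C=C isomer mixture) | COC(=O)C=C(CCc1ccc(OCc2ccccc2)cc1)O[Si](C)(C)C
F8 | step 4 | ({5-[4-(benzyloxy)phenyl]-1-methoxypenta-1,3-diene-1,3-diyl}bis(oxy))bis(trimethylsilane) (C=C isomer mixture) | COC(=CC(=CCc1ccc(OCc2ccccc2)cc1)O[Si](C)(C)C)O[Si](C)(C)C
F9 | step 4 | 1-[4-(benzyloxy)phenyl]-5-{2-[4-(benzyloxy)benzoyl]-6-[4-(benzyloxy)benzyl]-3-methoxy-3,5-bis(trimethylsilyloxy)cyclohexa-1,4-dien-1-yl}pent-2-yn-1-one (racemic mixture of diastereomers) | COC1(O[Si](C)(C)C)C=C(O[Si](C)(C)C)C(Cc2ccc(OCc3ccccc3)cc2)C(CCC#CC(=O)c2ccc(OCc3ccccc3)cc2)=C1C(=O)c1ccc(OCc2ccccc2)cc1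
F10 | step 4 | 1-[4-(benzyloxy)phenyl]-5-{2-[4-(benzyloxy)benzoyl]-6-[4-(benzyloxy)benzyl]-3,5-dihydroxyphenyl}pent-2-yn-1-one | O=C(C#CCCc1c(C(=O)c2ccc(OCc3ccccc3)cc2)c(O)cc(O)c1Cc1ccc(OCc2ccccc2)cc1)c1ccc(OCc2ccccc2)cc1
A1 | direct plan | methyl 3-(benzyloxy)-2,6-dibromo-5-methoxybenzoate | COC(=O)c1c(Br)c(OCc2ccccc2)cc(OC)c1Br
A2 | direct plan | 3-(benzyloxy)-2,6-bis[4-(benzyloxy)benzyl]-5-methoxybenzaldehyde | O=Cc1c(Cc2ccc(OCc3ccccc3)cc2)c(OCc2ccccc2)cc(OC)c1Cc1ccc(OCc2ccccc2)cc1
A3 | direct plan | methyl 4-(benzyloxy)-2-methylbenzoate | COC(=O)c1ccc(OCc2ccccc2)cc1C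
A4 | direct plan | (±)-6-(benzyloxy)-3-{3-(benzyloxy)-2,6-bis[4-(benzyloxy)benzyl]-5-methoxyphenyl}-3,4-dihydro-1H-isochromen-1-one | O=C1OC(Cc2cc(OCc3ccccc3)ccc12)c1c(Cc2ccc(OCc3ccccc3)cc2)c(OCc2ccccc2)cc(OC)c1Cc1ccc(OCc2ccccc2)cc1
A5 | direct plan | 4-(benzyloxy)-2-[2-{3-(benzyloxy)-2,6-bis[4-(benzyloxy)benzyl]-5-methoxyphenyl}ethyl]benzoic acid | OC(=O)c1ccc(OCc2ccccc2)cc1CCc1c(Cc2ccc(OCc3ccccc3)cc2)c(OCc2ccccc2)cc(OC)c1Cc1ccc(OCc2ccccc2)cc1
A6 | direct plan | [4-(benzyloxy)phenyl]{4-(benzyloxy)-2-[2-{3-(benzyloxy)-2,6-bis[4-(benzyloxy)benzyl]-5-methoxyphenyl}ethyl]phenyl}methanone | O=C(c1ccc(OCc2ccccc2)cc1)c1ccc(OCc2ccccc2)cc1CCc1c(Cc2ccc(OCc3ccccc3)cc2)c(OCc2ccccc2)cc(OC)c1Cc1ccc(OCc2ccccc2)cc1
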